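The synthesis rests on the C15–C16 bond of the tricosanoyl chain (ester carbonyl = C1), a bond between two unactivated CH2 carbons of the unbranched polymethylene chain, remote from the benzyl ester (the only functional group; the phenyl ring is a spectator). Because neither carbon offers a polar handle, both are united as primary radicals of like polarity in a crossed Kolbe electrolysis: nonanoic acid and the monobenzyl half-ester of hexadecanedioic acid each lose CO2 at a platinum anode, and the octyl and 14-(benzyloxycarbonyl)tetradecyl radicals combine to give the C23 ester in one operation. The precursor pair thus carries one sacrificial carboxyl group on each carbon of the future bond; no stereocentre or ring is involved.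

Key step: step 2

Remark on the chemistry: the target has no stereocentre. The monobenzyl half-ester of hexadecanedioic acid is assumed not to be a reliable catalogue item and is therefore made in step 1.

Step 1
Reactants: 1 hexadecanedioic acid (used in excess, about 2.5 equiv); 2 benzyl alcohol (1 equiv)
Product: 3 16-(benzyloxy)-16-oxohexadecanoic acid (monobenzyl hexadecanedioate)
Conditions: TsOH·H2O (cat.), toluene, reflux, Dean–Stark; cool, filter off unreacted 1, chromatography
Reagents that add atoms: none
Why: Fischer esterification with azeotropic removal of water, run statistically with the diacid in excess so that the monoester should dominate over the diester, with the sparingly soluble surplus diacid recovered by filtration.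

Step 2
Reactants: 3 16-(benzyloxy)-16-oxohexadecanoic acid (1 equiv); 4 nonanoic acid (about 6 equiv)
Product: 7 benzyl tricosanoate, via octyl radical 5 (not isolated), via 14-(benzyloxycarbonyl)tetradecyl radical 6 (not isolated)
Conditions: KOH (about 0.1 equiv per total acid), MeOH, Pt anode/Pt cathode, undivided cell, constant current (about 0.2 A cm−2), 45–50 °C, occasional polarity reversal; stopped while the electrolyte is still weakly acidic
Reagents that add atoms: none
Why: At a smooth platinum anode at high current density the carboxylates of 3 and 4 are each oxidised by one electron and lose CO2, giving the primary radicals 6 and 5 in the anode layer, which combine to form the C15–C16 bond while the carboxyl protons are reduced to hydrogen at the cathode. The reaction type is the crossed (mixed) Kolbe electrolysis of a fatty acid with a dicarboxylic acid half-ester, a radical–radical union of two like-polarity sp3 carbons. No ring is closed and no stereocentre is created. The selectivity required is cross- over homo-coupling, which is statistical; the large excess of cheap 4 should ensure that radical 6 is captured mainly by radical 5, and the two symmetrical by-products differ strongly in polarity from the product (a hydrocarbon and a diester) and should be separable by chromatography or crystallisation. Unstabilised primary radicals on platinum in weakly acidic methanol should resist further oxidation to cations, and the benzyl ester should survive because the medium never turns basic (no methanolysis) and the adsorbed carboxylate layer is discharged in preference to the phenyl ring.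

Compound list
1 | hexadecanedioic acid | OC(=O)CCCCCCCCCCCCCCC(=O)O | starting material
2 | benzyl alcohol | OCc1ccccc1 | starting material
3 | 16-(benzyloxy)-16-oxohexadecanoic acid (monobenzyl hexadecanedioate) | OC(=O)CCCCCCCCCCCCCCC(=O)OCc1ccccc1 | intermediate
4 | nonanoic acid | CCCCCCCCC(=O)O | starting material
5 | octyl radical | CCCCCCC[CH2] | intermediate (not isolated)
6 | 14-(benzyloxycarbonyl)tetradecyl radical | [CH2]CCCCCCCCCCCCCC(=O)OCc1ccccc1 | intermediate (not isolated)
7 | benzyl tricosanoate | CCCCCCCCCCCCCCCCCCCCCCC(=O)OCc1ccccc1 | target

Total step count: 2
Longest linear sequence: 2 steps (1 → 3 → 7)

Steps most likely to fail (the route has only two steps, so both are ranked):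

1. Step 2 (key step). Three processes could go wrong. Statistical homo-coupling of either radical would erode the cross-coupling. The waxy, methanol-insoluble product could coat and passivate the anode. Local alkalinity near the end of the electrolysis could cause methanolysis of the benzyl ester.
Fallback: the same C15–C16 bond is made by a polar, copper-catalysed alkyl–alkyl coupling instead of a radical dimerisation. The fallback sets out from benzyl alcohol 2, which is esterified with commercial 15-bromopentadecanoic acid (BrCCCCCCCCCCCCCCC(=O)O) under TsOH catalysis in toluene with a Dean–Stark trap to give benzyl 15-bromopentadecanoate F1. Slow addition of octylmagnesium bromide (CCCCCCCC[Mg]Br) to F1 in THF/NMP with catalytic Li2CuCl4 at about 0 °C (Kochi-type Cu-catalysed Grignard–alkyl bromide coupling, in which substitution at the primary bromide should outrun addition to the ester) should give the target, so the fallback comes back to the route at compound 7.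

2. Step 1. The statistical mono-esterification could give too much diester, and separating diacid, monoester and diester of similar long-chain character could be laborious.
Fallback: the two ends are differentiated by orthogonal protection instead of statistics. The fallback sets out from benzyl alcohol 2, which is coupled with commercial 16-(tert-butoxy)-16-oxohexadecanoic acid (CC(C)(C)OC(=O)CCCCCCCCCCCCCCC(=O)O) using DCC and catalytic DMAP in CH2Cl2 (Steglich esterification) to give benzyl tert-butyl hexadecanedioate F2. Treatment of F2 with TFA in CH2Cl2 at room temperature should cleave only the tert-butyl ester (acidolysis with loss of isobutene, benzyl ester stable), so the fallback comes back to the route at compound 3.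

Further compounds
F1 | step 2 | benzyl 15-bromopentadecanoate | BrCCCCCCCCCCCCCCC(=O)OCc1ccccc1
F2 | step 1 | benzyl tert-butyl hexadecanedioate | CC(C)(C)OC(=O)CCCCCCCCCCCCCCC(=O)OCc1ccccc1
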